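**Retrosynthetic overview**
1. Target 24 (germacrane numbering C1–C15; C6 R, C7 S, C8 R, C9 S; both ring olefins cis within the ring) ⇐ acid unmasking of the C14 acetal and C15 silyl ether of macrocycle 22.
2. 22 ⇐ ring-closing metathesis at C4=C5 of diene 21; the ten-membered carbocycle is formed last.
3. 21 ⇐ Nozaki–Hiyama–Kishi (NHK) C9–C10 coupling of aldehyde 19 with (Z)-vinyl iodide 8 (sets C9).
4. 19 ⇐ Barbier C7–C8 allylation of bromomethyl butenolide 12 with silyloxyacetaldehyde 13 (sets C7 and C8), then acylation with (S)-2-methylbutanoic acid 16.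
5. 12 (lactone ring, formed first; sets C6) ⇐ new enantioselective desymmetrising RCM of triene ester 11; 8 ⇐ Johnson–Claisen, Wittig and α-iodination from diol 1.

Assumption: the facial sense of the chiral ruthenium catalyst in step 8 cannot be predicted with certainty; the (4R,5R) ligand is written, and its (4S,5S) antipode is used if it delivers the enantiomer of 12.

**Route**

Step 1
Reactants: 1 2-methylenepropane-1,3-diol
Product: 2 2-(((tert-butyldimethylsilyl)oxy)methyl)prop-2-en-1-ol
Conditions: NaH (1.0 equiv), THF, 0 °C; then TBSCl (1.0 equiv), rt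
Reagents that add atoms: tert-butyldimethylsilyl chloride, CC(C)(C)[Si](C)(C)Cl
Why: One equivalent of NaH forms the monosodium alkoxide of the symmetrical diol, which is silylated once (Williamson-type O-silylation, monoprotection of a symmetrical diol); no stereocentre.

Step 2
Reactants: 2 2-(((tert-butyldimethylsilyl)oxy)methyl)prop-2-en-1-ol
Product: 4 ethyl 4-(((tert-butyldimethylsilyl)oxy)methyl)pent-4-enoate, via ketene acetal 3 (not isolated)
Conditions: MeC(OEt)3 (6 equiv), EtCO2H (5 mol%), 140 °C, EtOH distilled off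
Reagents that add atoms: triethyl orthoacetate, CCOC(C)(OCC)OCC
Why: Johnson–Claisen orthoester rearrangement: exchange and loss of ethanol give ketene acetal 3, whose [3,3]-sigmatropic shift builds C1–C3 and leaves the 1,1-disubstituted C4 olefin needed in step 14; no stereocentre.

Step 3
Reactants: 4 ethyl 4-(((tert-butyldimethylsilyl)oxy)methyl)pent-4-enoate
Product: 5 4-(((tert-butyldimethylsilyl)oxy)methyl)pent-4-enal
Conditions: i-Bu2AlH (1.05 equiv), CH2Cl2, −78 °C; then H2O
Reagents that add atoms: none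
Why: Partial ester reduction; the tetrahedral aluminium hemiacetal is stable at −78 °C and releases the aldehyde only on work-up.

Step 4
Reactants: 5 4-(((tert-butyldimethylsilyl)oxy)methyl)pent-4-enal
Product: 6 (E)-6-(((tert-butyldimethylsilyl)oxy)methyl)hepta-2,6-dienal
Conditions: Ph3P=CHCHO (1.2 equiv), toluene, 80 °C
Reagents that add atoms: (triphenylphosphoranylidene)acetaldehyde, O=CC=P(c1ccccc1)(c1ccccc1)c1ccccc1
Why: Wittig olefination with the stabilised formyl ylide gives the (E)-enal and adds C10 and C14.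

Step 5
Reactants: 6 (E)-6-(((tert-butyldimethylsilyl)oxy)methyl)hepta-2,6-dienal
Product: 7 (Z)-6-(((tert-butyldimethylsilyl)oxy)methyl)-2-iodohepta-2,6-dienal
Conditions: I2 (1.5 equiv), K2CO3 (1.2 equiv), DMAP (20 mol%), THF/H2O (1:1), rt, dark
Reagents that add atoms: iodine, [I][I]
Why: DMAP-catalysed α-iodination of the enal (conjugate addition of DMAP, iodination of the enolate, E1cB loss of DMAP) gives the thermodynamically preferred (Z)-α-iodoenal with iodine cis to the chain, which fixes the later ring-cis C1=C10 geometry; the inductively deactivated isolated 1,1-disubstituted olefin should not be iodinated under these buffered conditions.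

Step 6
Reactants: 7 (Z)-6-(((tert-butyldimethylsilyl)oxy)methyl)-2-iodohepta-2,6-dienal
Product: 8 (Z)-tert-butyl((6-iodo-7,7-dimethoxy-2-methylenehept-5-en-1-yl)oxy)dimethylsilane
Conditions: MeOSiMe3 (2.5 equiv), Me3SiOTf (5 mol%), CH2Cl2, −78 °C
Reagents that add atoms: methoxytrimethylsilane, CO[Si](C)(C)C
Why: Noyori acetalisation under aprotic conditions masks the C14 aldehyde as its dimethyl acetal without touching the primary TBS ether or the vinyl iodide.

Step 7
Reactants: 9 penta-1,4-dien-3-ol; 10 2-(bromomethyl)acrylic acid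
Product: 11 penta-1,4-dien-3-yl 2-(bromomethyl)acrylate
Conditions: iPrN=C=NiPr (1.1 equiv), DMAP (5 mol%), CH2Cl2, 0 °C
Reagents that add atoms: none
Why: Carbodiimide (Steglich) esterification of the achiral secondary alcohol at 0 °C, where catalytic DMAP acylates faster than it displaces the allylic bromide.

Step 8
Reactants: 11 penta-1,4-dien-3-yl 2-(bromomethyl)acrylate
Product: 12 (R)-3-(bromomethyl)-5-vinylfuran-2(5H)-one
Conditions: RuI2(L)(=CH-C6H4-2-OiPr) (5 mol%; L = (4R,5R)-1,3-bis(2-isopropylphenyl)-4,5-diphenylimidazolidin-2-ylidene), toluene (0.02 mol/L), 40 °C, Ar sparge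
Reagents that add atoms: none
Why: Proposed new method: enantioselective desymmetrising ring-closing metathesis of a divinylcarbinyl 2-substituted acrylate; the ruthenium alkylidene forms reversibly on either enantiotopic vinyl group (fast degenerate exchange) and the slower ring closure onto the electron-poor 1,1-disubstituted acrylate olefin is enantio-determining (Curtin–Hammett), the geared C2-symmetric diphenyl-backbone carbene holding the spectator vinyl group away from the ortho-isopropyl aryl wing so that one vinyl group closes to the butenolide and C6 becomes R; the closest known reactions are the desymmetrising RCM of trienyl ethers to dihydrofurans with this catalyst family and the achiral RCM of methacrylates of allylic alcohols to butenolides, whereas enantioselective closure onto an acrylate to give a γ-vinyl butenolide has not been shown.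

Step 9
Reactants: 12 (R)-3-(bromomethyl)-5-vinylfuran-2(5H)-one; 13 2-((tert-butyldimethylsilyl)oxy)acetaldehyde
Product: 15 (4R,5R)-4-((R)-2-((tert-butyldimethylsilyl)oxy)-1-hydroxyethyl)-3-methylene-5-vinyldihydrofuran-2(3H)-one, via allylzinc bromide 14 (not isolated)
Conditions: Zn dust (3 equiv), 13 (2 equiv), THF/sat. aq. NH4Cl (2:1), 0 °C
Reagents that add atoms: none
Why: Barbier allylation: zinc inserts into the allylic C–Br bond and allylzinc 14 adds through its ring carbon (SE2') in a closed chair transition state, on the face anti to the C6 vinyl group and with the aldehyde substituent equatorial, giving the 6,7-trans α-methylene lactone and the C8 carbinol configuration of the target (known reactivity of 3-(bromomethyl)butenolides).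

Step 10
Reactants: 15 (4R,5R)-4-((R)-2-((tert-butyldimethylsilyl)oxy)-1-hydroxyethyl)-3-methylene-5-vinyldihydrofuran-2(3H)-one; 16 (S)-2-methylbutanoic acid
Product: 17 (R)-2-((tert-butyldimethylsilyl)oxy)-1-((2R,3S)-4-methylene-5-oxo-2-vinyltetrahydrofuran-3-yl)ethyl (S)-2-methylbutanoate
Conditions: 16 (2 equiv), iPrN=C=NiPr (2 equiv), DMAP (0.2 equiv), CH2Cl2, 0 °C to rt
Reagents that add atoms: none
Why: Steglich esterification of the C8 hydroxyl with the chiral-pool acid brings in the (S)-configured side chain without touching C6–C8, and it turns any minor enantiomer from step 8 into a separable diastereomer.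

Step 11
Reactants: 17 (R)-2-((tert-butyldimethylsilyl)oxy)-1-((2R,3S)-4-methylene-5-oxo-2-vinyltetrahydrofuran-3-yl)ethyl (S)-2-methylbutanoate
Product: 18 (R)-2-hydroxy-1-((2R,3S)-4-methylene-5-oxo-2-vinyltetrahydrofuran-3-yl)ethyl (S)-2-methylbutanoate
Conditions: HF·pyridine, pyridine, THF, 0 °C
Reagents that add atoms: none
Why: Fluoride cleavage of the primary TBS ether under buffered, weakly acidic conditions, chosen to suppress 1,2-acyl migration from O8 to the new primary hydroxyl; the product is used at once.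

Step 12
Reactants: 18 (R)-2-hydroxy-1-((2R,3S)-4-methylene-5-oxo-2-vinyltetrahydrofuran-3-yl)ethyl (S)-2-methylbutanoate
Product: 19 (R)-1-((2R,3S)-4-methylene-5-oxo-2-vinyltetrahydrofuran-3-yl)-2-oxoethyl (S)-2-methylbutanoate
Conditions: Dess–Martin periodinane (1.3 equiv), CH2Cl2, 0 °C to rt
Reagents that add atoms: none
Why: Dess–Martin oxidation under neutral conditions gives the α-acyloxy aldehyde without epimerising C8; it is used crude.

Step 13
Reactants: 19 (R)-1-((2R,3S)-4-methylene-5-oxo-2-vinyltetrahydrofuran-3-yl)-2-oxoethyl (S)-2-methylbutanoate; 8 (Z)-tert-butyl((6-iodo-7,7-dimethoxy-2-methylenehept-5-en-1-yl)oxy)dimethylsilane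
Product: 21 (1R,2S,E)-7-(((tert-butyldimethylsilyl)oxy)methyl)-3-(dimethoxymethyl)-2-hydroxy-1-((2R,3S)-4-methylene-5-oxo-2-vinyltetrahydrofuran-3-yl)octa-3,7-dien-1-yl (S)-2-methylbutanoate, via alkenylchromium dichloride 20 (not isolated)
Conditions: 8 (1.5 equiv), CrCl2 (6 equiv), NiCl2 (2 mol%), DMSO/THF (3:1), rt
Reagents that add atoms: none
Why: Nozaki–Hiyama–Kishi reaction: zerovalent nickel inserts into the C–I bond, transmetalation gives alkenylchromium 20 with retention of olefin geometry, and 20 adds only to the aldehyde in the polar Felkin–Anh sense (anti to the acyloxy group), setting C9 as S (8,9-anti) and leaving the C9 hydroxyl free as in the target.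

Step 14
Reactants: 21 (1R,2S,E)-7-(((tert-butyldimethylsilyl)oxy)methyl)-3-(dimethoxymethyl)-2-hydroxy-1-((2R,3S)-4-methylene-5-oxo-2-vinyltetrahydrofuran-3-yl)octa-3,7-dien-1-yl (S)-2-methylbutanoate
Product: 22 (3aS,4R,5S,6E,10E,11aR)-10-(((tert-butyldimethylsilyl)oxy)methyl)-6-(dimethoxymethyl)-5-hydroxy-3-methylene-2-oxo-2,3,3a,4,5,8,9,11a-octahydrocyclodeca[b]furan-4-yl (S)-2-methylbutanoate
Conditions: second-generation Hoveyda–Grubbs catalyst RuCl2(H2IMes)(=CH-C6H4-2-OiPr) (2 × 7.5 mol%; H2IMes = 1,3-dimesitylimidazolidin-2-ylidene), toluene (0.001 mol/L), 80 °C, Ar sparge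
Reagents that add atoms: none
Why: Ring-closing metathesis: the ruthenium alkylidene forms at the monosubstituted C5 vinyl group and closes onto the 1,1-disubstituted C4 olefin with loss of ethylene; the ten-membered ring, already folded by the cis C1=C10 olefin and the trans-fused lactone, is expected to close to the less strained ring-cis C4=C5 geometry.

Step 15
Reactants: 22 (3aS,4R,5S,6E,10E,11aR)-10-(((tert-butyldimethylsilyl)oxy)methyl)-6-(dimethoxymethyl)-5-hydroxy-3-methylene-2-oxo-2,3,3a,4,5,8,9,11a-octahydrocyclodeca[b]furan-4-yl (S)-2-methylbutanoate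
Product: 24 (3aS,4R,5S,6E,10E,11aR)-6-formyl-5-hydroxy-10-(hydroxymethyl)-3-methylene-2-oxo-2,3,3a,4,5,8,9,11a-octahydrocyclodeca[b]furan-4-yl (S)-2-methylbutanoate, via silyl ether aldehyde 23 (not isolated)
Conditions: 48% aq. HF (excess), MeCN, 0 °C to rt
Reagents that add atoms: water, O
Why: Aqueous acid hydrolyses the dimethyl acetal to the conjugated C14 aldehyde (no α-hydrogen at C10, so no isomerisation) and HF cleaves the primary TBS ether, unveiling the target without base that could trigger acyl migration or conjugate addition to the α-methylene lactone.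

**Compound list**
1 | 2-methylenepropane-1,3-diol | C=C(CO)CO | starting material
2 | 2-(((tert-butyldimethylsilyl)oxy)methyl)prop-2-en-1-ol | C=C(CO)CO[Si](C)(C)C(C)(C)C | intermediate
3 | tert-butyl((2-(((1-ethoxyvinyl)oxy)methyl)allyl)oxy)dimethylsilane (ketene acetal) | C=C(OCC)OCC(=C)CO[Si](C)(C)C(C)(C)C | intermediate
4 | ethyl 4-(((tert-butyldimethylsilyl)oxy)methyl)pent-4-enoate | CCOC(=O)CCC(=C)CO[Si](C)(C)C(C)(C)C | intermediate
5 | 4-(((tert-butyldimethylsilyl)oxy)methyl)pent-4-enal | O=CCCC(=C)CO[Si](C)(C)C(C)(C)C | intermediate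
6 | (E)-6-(((tert-butyldimethylsilyl)oxy)methyl)hepta-2,6-dienal | O=C/C=C/CCC(=C)CO[Si](C)(C)C(C)(C)C | intermediate
7 | (Z)-6-(((tert-butyldimethylsilyl)oxy)methyl)-2-iodohepta-2,6-dienal | O=C/C([I])=C/CCC(=C)CO[Si](C)(C)C(C)(C)C | intermediate
8 | (Z)-tert-butyl((6-iodo-7,7-dimethoxy-2-methylenehept-5-en-1-yl)oxy)dimethylsilane | COC(OC)/C([I])=C/CCC(=C)CO[Si](C)(C)C(C)(C)C | intermediate
9 | penta-1,4-dien-3-ol | C=CC(O)C=C | starting material
10 | 2-(bromomethyl)acrylic acid | C=C(CBr)C(=O)O | starting material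
11 | penta-1,4-dien-3-yl 2-(bromomethyl)acrylate | C=CC(C=C)OC(=O)C(=C)CBr | intermediate
12 | (R)-3-(bromomethyl)-5-vinylfuran-2(5H)-one | O=C1O[C@H](C=C)C=C1CBr | intermediate
13 | 2-((tert-butyldimethylsilyl)oxy)acetaldehyde | O=CCO[Si](C)(C)C(C)(C)C | starting material
14 | bromo(((R)-2-oxo-5-vinyl-2,5-dihydrofuran-3-yl)methyl)zinc (allylzinc bromide) | Br[Zn]CC1=C[C@@H](C=C)OC1=O | intermediate
15 | (4R,5R)-4-((R)-2-((tert-butyldimethylsilyl)oxy)-1-hydroxyethyl)-3-methylene-5-vinyldihydrofuran-2(3H)-one | C=C1C(=O)O[C@H](C=C)[C@H]1[C@@H](O)CO[Si](C)(C)C(C)(C)C | intermediate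
16 | (S)-2-methylbutanoic acid | CC[C@H](C)C(=O)O | starting material
17 | (R)-2-((tert-butyldimethylsilyl)oxy)-1-((2R,3S)-4-methylene-5-oxo-2-vinyltetrahydrofuran-3-yl)ethyl (S)-2-methylbutanoate | C=C1C(=O)O[C@H](C=C)[C@H]1[C@@H](OC(=O)[C@@H](C)CC)CO[Si](C)(C)C(C)(C)C | intermediate
18 | (R)-2-hydroxy-1-((2R,3S)-4-methylene-5-oxo-2-vinyltetrahydrofuran-3-yl)ethyl (S)-2-methylbutanoate | C=C1C(=O)O[C@H](C=C)[C@H]1[C@@H](OC(=O)[C@@H](C)CC)CO | intermediate
19 | (R)-1-((2R,3S)-4-methylene-5-oxo-2-vinyltetrahydrofuran-3-yl)-2-oxoethyl (S)-2-methylbutanoate | C=C1C(=O)O[C@H](C=C)[C@H]1[C@@H](OC(=O)[C@@H](C)CC)C=O | intermediate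
20 | dichloro((Z)-6-(((tert-butyldimethylsilyl)oxy)methyl)-1,1-dimethoxyhepta-2,6-dien-2-yl)chromium (alkenylchromium dichloride) | Cl[Cr](Cl)/C(C(OC)OC)=C\CCC(=C)CO[Si](C)(C)C(C)(C)C | intermediate
21 | (1R,2S,E)-7-(((tert-butyldimethylsilyl)oxy)methyl)-3-(dimethoxymethyl)-2-hydroxy-1-((2R,3S)-4-methylene-5-oxo-2-vinyltetrahydrofuran-3-yl)octa-3,7-dien-1-yl (S)-2-methylbutanoate | C=C1C(=O)O[C@H](C=C)[C@H]1[C@@H](OC(=O)[C@@H](C)CC)[C@@H](O)/C(C(OC)OC)=C\CCC(=C)CO[Si](C)(C)C(C)(C)C | intermediate
22 | (3aS,4R,5S,6E,10E,11aR)-10-(((tert-butyldimethylsilyl)oxy)methyl)-6-(dimethoxymethyl)-5-hydroxy-3-methylene-2-oxo-2,3,3a,4,5,8,9,11a-octahydrocyclodeca[b]furan-4-yl (S)-2-methylbutanoate | C=C1C(=O)O[C@@H]2/C=C(/CO[Si](C)(C)C(C)(C)C)CC/C=C(/C(OC)OC)[C@H](O)[C@H](OC(=O)[C@@H](C)CC)[C@@H]12 | intermediate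
23 | (3aS,4R,5S,6E,10E,11aR)-10-(((tert-butyldimethylsilyl)oxy)methyl)-6-formyl-5-hydroxy-3-methylene-2-oxo-2,3,3a,4,5,8,9,11a-octahydrocyclodeca[b]furan-4-yl (S)-2-methylbutanoate (silyl ether aldehyde) | C=C1C(=O)O[C@@H]2/C=C(/CO[Si](C)(C)C(C)(C)C)CC/C=C(/C=O)[C@H](O)[C@H](OC(=O)[C@@H](C)CC)[C@@H]12 | intermediate
24 | (3aS,4R,5S,6E,10E,11aR)-6-formyl-5-hydroxy-10-(hydroxymethyl)-3-methylene-2-oxo-2,3,3a,4,5,8,9,11a-octahydrocyclodeca[b]furan-4-yl (S)-2-methylbutanoate (CNP0331447.11) | C=C1C(=O)O[C@@H]2/C=C(/CO)CC/C=C(/C=O)[C@H](O)[C@H](OC(=O)[C@@H](C)CC)[C@@H]12 | target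

**Step count and risk**

Total step count: 15. Longest linear sequence: 9 steps (steps 7–15; the branch through steps 1–6 and 13–15 is also 9).

The three steps most likely to fail are steps 8, 14 and 13.

Step 8 (proposed new desymmetrising RCM; risk: low enantioselectivity or poor turnover with the acrylate). The fallback uses known chemistry and sets the C6 centre by a Sharpless kinetic resolution. It sets out from acid 10. Commercial racemic (E)-hexa-1,4-dien-3-ol is resolved with Ti(OiPr)4 (10 mol%), D-(−)-diisopropyl tartrate (12 mol%) and t-BuOOH (0.6 equiv) over 4 Å molecular sieves in CH2Cl2 at −20 °C. This epoxidises the propenyl group of the (R)-enantiomer to (R)-1-((2R,3R)-3-methyloxiran-2-yl)prop-2-en-1-ol F2, which is removed, and leaves (S,E)-hexa-1,4-dien-3-ol F1. F1 is esterified with 10 (iPrN=C=NiPr, cat. DMAP, CH2Cl2, 0 °C) to (S,E)-hexa-1,4-dien-3-yl 2-(bromomethyl)acrylate F3. F3 is ring-closed with the second-generation Grubbs catalyst RuCl2(H2IMes)(PCy3)(=CHPh) (CH2Cl2, 40 °C), mainly through the more reactive terminal vinyl group, to (R,E)-3-(bromomethyl)-5-(prop-1-en-1-yl)furan-2(5H)-one F4; any 5-vinyl butenolide formed through the propenyl group has the opposite configuration and is separated here. Ethenolysis of F4 (ethylene, 1 atm, second-generation Hoveyda–Grubbs catalyst RuCl2(H2IMes)(=CH-C6H4-2-OiPr), CH2Cl2, rt) trims the propenyl group to vinyl and gives 12, where the route is rejoined.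

Step 14 (ten-membered ring by RCM with a trisubstituted olefin; risk: oligomerisation or no closure). The fallback closes the ring at C9–C10 by an intramolecular NHK reaction instead. The C4=C5 olefin is made beforehand by a cross-metathesis that is E-selective because C15 is carried as a conjugated aldehyde. It sets out from 8 and 19. Compound 8 is desilylated (Bu4NF, THF, 0 °C) to (Z)-6-iodo-7,7-dimethoxy-2-methylenehept-5-en-1-ol F6 and oxidised (MnO2, CH2Cl2, rt) to (Z)-6-iodo-7,7-dimethoxy-2-methylenehept-5-enal F7. Cross-metathesis of the vinyl group of 19 with F7 (3 equiv, second-generation Hoveyda–Grubbs catalyst RuCl2(H2IMes)(=CH-C6H4-2-OiPr), CH2Cl2, 40 °C) gives (R)-1-((2R,3S)-2-((1E,5Z)-2-formyl-6-iodo-7,7-dimethoxyhepta-1,5-dien-1-yl)-4-methylene-5-oxotetrahydrofuran-3-yl)-2-oxoethyl (S)-2-methylbutanoate F8. In F8, C6 is trans to the formyl group, which is the thermodynamic enal geometry and the ring-cis geometry required. Luche reduction (NaBH4, CeCl3·7H2O, MeOH, −78 °C) reduces the conjugated aldehyde while the α-acyloxy aldehyde is masked in situ as its hemiacetal; this chemoselectivity is the weak point of the fallback. It gives (R)-1-((2R,3S)-2-((1E,5Z)-2-(hydroxymethyl)-6-iodo-7,7-dimethoxyhepta-1,5-dien-1-yl)-4-methylene-5-oxotetrahydrofuran-3-yl)-2-oxoethyl (S)-2-methylbutanoate F9. NHK macrocyclisation (CrCl2, cat. NiCl2, DMSO/THF, 0.002 mol/L, rt) closes the ten-membered ring with the same Felkin–Anh preference to (3aS,4R,5S,6E,10E,11aR)-6-(dimethoxymethyl)-5-hydroxy-10-(hydroxymethyl)-3-methylene-2-oxo-2,3,3a,4,5,8,9,11a-octahydrocyclodeca[b]furan-4-yl (S)-2-methylbutanoate F10. Hydrolysis of the acetal (pyridinium p-toluenesulfonate, acetone/H2O, rt) gives 24, so this fallback comes back to the route at the target.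

Step 13 (intermolecular NHK addition; risk: poor 8,9-anti to syn ratio at C9). The fallback sets C9 by ketone reduction instead of by addition. It sets out from 21, obtained as a mixture with its C9 epimer. Oxidation with Dess–Martin periodinane (CH2Cl2, 0 °C) gives (R,Z)-7-(((tert-butyldimethylsilyl)oxy)methyl)-3-(dimethoxymethyl)-1-((2R,3S)-4-methylene-5-oxo-2-vinyltetrahydrofuran-3-yl)-2-oxoocta-3,7-dien-1-yl (S)-2-methylbutanoate F5. Corey–Bakshi–Shibata reduction of F5 with (S)-2-methyl-CBS-oxazaborolidine (20 mol%) and catecholborane (toluene, −78 °C) should give the 9S alcohol, with the fully substituted alkenyl group acting as the large substituent. This returns 21 as a single C9 epimer, where the route is rejoined.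

**Further compounds**
F1 | step 8 | (S,E)-hexa-1,4-dien-3-ol | O[C@H](/C=C/C)C=C
F2 | step 8 | (R)-1-((2R,3R)-3-methyloxiran-2-yl)prop-2-en-1-ol | C=C[C@@H](O)[C@H]1O[C@@H]1C
F3 | step 8 | (S,E)-hexa-1,4-dien-3-yl 2-(bromomethyl)acrylate | C=C(CBr)C(=O)O[C@H](/C=C/C)C=C
F4 | step 8 | (R,E)-3-(bromomethyl)-5-(prop-1-en-1-yl)furan-2(5H)-one | O=C1O[C@H](/C=C/C)C=C1CBr
F5 | step 13 | (R,Z)-7-(((tert-butyldimethylsilyl)oxy)methyl)-3-(dimethoxymethyl)-1-((2R,3S)-4-methylene-5-oxo-2-vinyltetrahydrofuran-3-yl)-2-oxoocta-3,7-dien-1-yl (S)-2-methylbutanoate | C=C1C(=O)O[C@H](C=C)[C@H]1[C@@H](OC(=O)[C@@H](C)CC)C(=O)/C(C(OC)OC)=C\CCC(=C)CO[Si](C)(C)C(C)(C)C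
F6 | step 14 | (Z)-6-iodo-7,7-dimethoxy-2-methylenehept-5-en-1-ol | COC(OC)/C([I])=C/CCC(=C)CO
F7 | step 14 | (Z)-6-iodo-7,7-dimethoxy-2-methylenehept-5-enal | COC(OC)/C([I])=C/CCC(=C)C=O
F8 | step 14 | (R)-1-((2R,3S)-2-((1E,5Z)-2-formyl-6-iodo-7,7-dimethoxyhepta-1,5-dien-1-yl)-4-methylene-5-oxotetrahydrofuran-3-yl)-2-oxoethyl (S)-2-methylbutanoate | C=C1C(=O)O[C@H](/C=C(/C=O)CC/C=C(\[I])C(OC)OC)[C@H]1[C@@H](OC(=O)[C@@H](C)CC)C=O
F9 | step 14 | (R)-1-((2R,3S)-2-((1E,5Z)-2-(hydroxymethyl)-6-iodo-7,7-dimethoxyhepta-1,5-dien-1-yl)-4-methylene-5-oxotetrahydrofuran-3-yl)-2-oxoethyl (S)-2-methylbutanoate | C=C1C(=O)O[C@H](/C=C(/CO)CC/C=C(\[I])C(OC)OC)[C@H]1[C@@H](OC(=O)[C@@H](C)CC)C=O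
F10 | step 14 | (3aS,4R,5S,6E,10E,11aR)-6-(dimethoxymethyl)-5-hydroxy-10-(hydroxymethyl)-3-methylene-2-oxo-2,3,3a,4,5,8,9,11a-octahydrocyclodeca[b]furan-4-yl (S)-2-methylbutanoate | C=C1C(=O)O[C@@H]2/C=C(/CO)CC/C=C(/C(OC)OC)[C@H](O)[C@H](OC(=O)[C@@H](C)CC)[C@@H]12
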